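**Strategy**

Rubrolide A is dissected into two arylacetylene units and CO2: in the furan-2(5H)-one ring, C3–C4 comes from one alkyne, C5 with the exocyclic benzylidene CH from the other, and C2 with both oxygens from carbon dioxide. The key step joins the three components on nickel: oxidative cyclization of 4-ethynylanisole with CO2 forms C2–C3, and transmetalation of the resulting nickelalactone with the zinc acetylide of the same alkyne, then reductive elimination, forms C4–C5. Its precursors are thus one commercial alkyne, used once as such and once as its alkynylzinc chloride, and CO2. Silver-catalysed 5-exo-dig lactonization of the (Z)-enynoic acid, demethylation and fourfold ortho-bromination complete the route.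

Key step: step 2

Remark on the chemistry: the phenols are carried as methyl ethers and the four bromine atoms are introduced last, because zerovalent nickel would insert into aryl–bromine bonds. The key step consumes two molecules of the alkyne, one as compound 1 and one as the alkynylzinc chloride 3 made from 1 in step 1 and used as a THF solution. Atom numbers are those of the furan-2(5H)-one ring of the target throughout.

**Route**

Step 1
Reactants: 1 4-ethynylanisole
Product: 3 [(4-methoxyphenyl)ethynyl]zinc chloride (THF solution), via lithium acetylide 2 (not isolated)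
Conditions: n-BuLi (1.0 equiv), THF, −78 °C; then ZnCl2 (1.05 equiv, THF), −78 → 0 °C
Reagents that add atoms: zinc chloride, Cl[Zn]Cl
Why: Deprotonation of the terminal alkyne by n-BuLi and salt metathesis of the lithium acetylide with ZnCl2 (lithium-to-zinc transmetalation) should give the alkynylzinc chloride, the standard preparation of alkynylzinc reagents for Negishi-type couplings.

Step 2
Reactants: 1 4-ethynylanisole; 3 [(4-methoxyphenyl)ethynyl]zinc chloride; 4 carbon dioxide
Product: 6 (Z)-3,5-bis(4-methoxyphenyl)pent-2-en-4-ynoic acid, via nickelalactone 5 (not isolated)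
Conditions: (a) Ni(cod)2 (1.1 equiv), DBU (2.2 equiv), CO2 (1 atm), THF, 0 °C, slow addition of 1; (b) CO2 replaced by Ar, then 3 (2.5 equiv, THF solution from step 1), 0 °C → rt; (c) 1 M HCl
Reagents that add atoms: carbon dioxide (compound 4), O=C=O
Why: Proposed new method: oxidative cyclization of alkyne 1 and CO2 on zerovalent nickel should give the five-membered nickelalactone 5 (C2–C3 bond), whose Ni–O bond is opened by transmetalation with zinc acetylide 3, and C(sp2)–C(sp) reductive elimination from the resulting alkenyl(alkynyl)nickel should then form C4–C5. The closest known reaction type is the nickel-promoted alkylative and arylative carboxylation of terminal alkynes with CO2 and organozinc reagents; only the alkynylzinc partner is new, and alkynylzincs are known to transmetalate readily to divalent nickel. No ring is closed in the isolated product; the transient oxanickelacycle closes by oxidative cyclometalation. No stereocentre is formed, but the C3=C4 geometry is fixed because carboxylate and nickel are cis in the metallacycle and the alkynyl group replaces nickel with retention, so that CO2H and the alkyne end up cis as the later lactonization requires. The step needs regioselectivity (CO2 at the terminal CH carbon, nickel and hence the alkynyl group at the aryl-bearing carbon), which should be secured by C–C bond formation at the unhindered terminus and by the aryl group stabilising the Ni–C bond; slow addition of 1 and removal of CO2 before 3 is added should suppress alkyne oligomerization and carboxylation of the acetylide.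

Step 3
Reactants: 6 (Z)-3,5-bis(4-methoxyphenyl)pent-2-en-4-ynoic acid
Product: 7 (Z)-5-(4-methoxybenzylidene)-4-(4-methoxyphenyl)furan-2(5H)-one
Conditions: Ag2CO3 (10 mol %), DMF, rt, dark
Reagents that add atoms: none
Why: Silver-catalysed cycloisomerization of a (Z)-2-en-4-ynoic acid should proceed by 5-exo-dig anti-addition of the carboxylate oxygen and silver across the alkyne (forming O1–C5) and protodeargentation with retention, which places the anisyl group cis to the ring oxygen and so gives the (Z)-benzylidene butenolide.

Step 4
Reactants: 7 (Z)-5-(4-methoxybenzylidene)-4-(4-methoxyphenyl)furan-2(5H)-one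
Product: 8 rubrolide E, (Z)-5-(4-hydroxybenzylidene)-4-(4-hydroxyphenyl)furan-2(5H)-one
Conditions: BBr3 (6 equiv), CH2Cl2, −78 °C → rt; then H2O
Reagents that add atoms: none
Why: Lewis-acid cleavage of aryl methyl ethers with BBr3 (bromide attacks the O-methyl group of the boron-complexed ether) should free both phenols, while the enol lactone and the (Z)-alkene are not expected to react at these temperatures.

Step 5
Reactants: 8 rubrolide E
Product: 9 rubrolide A, (Z)-5-(3,5-dibromo-4-hydroxybenzylidene)-4-(3,5-dibromo-4-hydroxyphenyl)furan-2(5H)-one
Conditions: Br2 (4.2 equiv), NaOAc (4.5 equiv), AcOH, 15 °C → rt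
Reagents that add atoms: bromine, BrBr
Why: Electrophilic aromatic bromination should take place at the four positions ortho to the phenolic OH groups (para positions are blocked), which are far more nucleophilic than the exocyclic alkene deactivated by conjugation with the lactone carbonyl, so four equivalents in buffered AcOH should stop at the tetrabromide.

**Compound list**

1 | 4-ethynylanisole (1-ethynyl-4-methoxybenzene) | C#Cc1ccc(OC)cc1 | starting material
2 | lithium (4-methoxyphenyl)acetylide | [Li]C#Cc1ccc(OC)cc1 | intermediate
3 | [(4-methoxyphenyl)ethynyl]zinc chloride | Cl[Zn]C#Cc1ccc(OC)cc1 | intermediate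
4 | carbon dioxide | O=C=O | starting material
5 | nickelalactone, 3-(4-methoxyphenyl)-1-oxa-2-nickelacyclopent-3-en-5-one (DBU ligands on nickel not drawn) | O=C1C=C(c2ccc(OC)cc2)[Ni]O1 | intermediate
6 | (Z)-3,5-bis(4-methoxyphenyl)pent-2-en-4-ynoic acid (CO2H and alkynyl group cis) | OC(=O)/C=C(\C#Cc1ccc(OC)cc1)c1ccc(OC)cc1 | intermediate
7 | (Z)-5-(4-methoxybenzylidene)-4-(4-methoxyphenyl)furan-2(5H)-one | O=C1C=C(c2ccc(OC)cc2)/C(=C/c2ccc(OC)cc2)O1 | intermediate
8 | rubrolide E, (Z)-5-(4-hydroxybenzylidene)-4-(4-hydroxyphenyl)furan-2(5H)-one | O=C1C=C(c2ccc(O)cc2)/C(=C/c2ccc(O)cc2)O1 | intermediate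
9 | rubrolide A, (Z)-5-(3,5-dibromo-4-hydroxybenzylidene)-4-(3,5-dibromo-4-hydroxyphenyl)furan-2(5H)-one | O=C1C=C(c2cc(Br)c(O)c(Br)c2)/C(=C/c2cc(Br)c(O)c(Br)c2)O1 | target

**Summary**

Total step count: 5. Longest linear sequence: 5 steps (1 → 3 → 6 → 7 → 8 → 9).

**Steps most likely to fail**

1. Step 2 (proposed new method). The alkynyl group may transfer too slowly from zinc to the nickelalactone, so that protonolysis on work-up returns only the cinnamic acid. Nickel-mediated oligomerization of the terminal alkyne and zinc-promoted 6-endo closure of the product carboxylate are further risks. The fallback uses known reactions only, sets out from 1 and comes back to the route at 7. Deprotonation of 1 (n-BuLi, THF, −78 °C, by way of lithium acetylide 2) and carboxylation with 4 should give 3-(4-methoxyphenyl)prop-2-ynoic acid F1. Anti-hydroiodination (NaI, AcOH, 110 °C) should give (Z)-3-iodo-3-(4-methoxyphenyl)prop-2-enoic acid F2. Sonogashira coupling of F2 with a second portion of 1 (Pd(PPh3)4, CuI, Et3N, MeCN, rt) should be followed in the same flask by lactonization of the enynoate to 7. C2–C3 and C4–C5 are then made in separate operations.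

2. Step 3. The carboxylate may attack the anisyl-bearing alkyne carbon instead (6-endo-dig closure to the isomeric 2-pyranone), since the electron-rich aryl group stabilises positive charge there. The fallback avoids any alkyne cyclization, sets out from 1 by way of nickelalactone 5 (generated from 1 and 4 as in step 2) and comes back at 7. Treatment of 5 with Me2Zn in place of 3 (the known methylative variant) should give (E)-3-(4-methoxyphenyl)but-2-enoic acid F3, with CH3 cis to CO2H. Wohl–Ziegler bromination (NBS, AIBN, PhCF3, 80 °C) should give (Z)-4-bromo-3-(4-methoxyphenyl)but-2-enoic acid F4. NaHCO3 should close F4 by intramolecular carboxylate alkylation to 4-(4-methoxyphenyl)furan-2(5H)-one F5. Vinylogous Mukaiyama aldol addition of F5 to commercial 4-methoxybenzaldehyde (TBSOTf, i-Pr2NEt, CH2Cl2) should give 5-[(tert-butyldimethylsilyloxy)(4-methoxyphenyl)methyl]-4-(4-methoxyphenyl)furan-2(5H)-one F6. DBU in the same flask should eliminate silanol to the (Z)-benzylidene compound 7.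

3. Step 5. Bromine may also attack C3 or the exocyclic alkene through the vinylogous conjugation of the benzylidene phenol, or bromination may stop early and give mixtures. The fallback brings both dibromophenol rings in ready-made and forms the lactone afterwards; it sets out from 4, with commercial 3,5-dibromo-4-hydroxybenzaldehyde as an additional purchased material, and comes back at 9. The aldehyde is O-methylated (MeI, K2CO3, DMF) to 3,5-dibromo-4-methoxybenzaldehyde F7. Ohira–Bestmann homologation (dimethyl (1-diazo-2-oxopropyl)phosphonate, K2CO3, MeOH) should give 1,3-dibromo-5-ethynyl-2-methoxybenzene F8. Carboxylation of F8 with 4 (AgI cat., Cs2CO3, DMF, 50 °C; then HCl) should give 3-(3,5-dibromo-4-methoxyphenyl)prop-2-ynoic acid F9. Hydroiodination (NaI, AcOH, 110 °C) should give (Z)-3-(3,5-dibromo-4-methoxyphenyl)-3-iodoprop-2-enoic acid F10. Tandem Sonogashira coupling–lactonization of F10 with F8 (Pd(PPh3)4, CuI, Et3N, MeCN, rt; the vinyl iodide should react before the aryl bromides) should give (Z)-5-(3,5-dibromo-4-methoxybenzylidene)-4-(3,5-dibromo-4-methoxyphenyl)furan-2(5H)-one F11. BBr3 (CH2Cl2, −78 °C → rt) should then give 9.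

**Further compounds**

F1 | step 2 | 3-(4-methoxyphenyl)prop-2-ynoic acid | OC(=O)C#Cc1ccc(OC)cc1
F2 | step 2 | (Z)-3-iodo-3-(4-methoxyphenyl)prop-2-enoic acid | OC(=O)/C=C(\I)c1ccc(OC)cc1
F3 | step 3 | (E)-3-(4-methoxyphenyl)but-2-enoic acid | C/C(=C\C(=O)O)c1ccc(OC)cc1
F4 | step 3 | (Z)-4-bromo-3-(4-methoxyphenyl)but-2-enoic acid | BrC/C(=C\C(=O)O)c1ccc(OC)cc1
F5 | step 3 | 4-(4-methoxyphenyl)furan-2(5H)-one | O=C1C=C(c2ccc(OC)cc2)CO1
F6 | step 3 | 5-[(tert-butyldimethylsilyloxy)(4-methoxyphenyl)methyl]-4-(4-methoxyphenyl)furan-2(5H)-one (mixture of diastereomers) | O=C1C=C(c2ccc(OC)cc2)C(C(O[Si](C)(C)C(C)(C)C)c2ccc(OC)cc2)O1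
F7 | step 5 | 3,5-dibromo-4-methoxybenzaldehyde | COc1c(Br)cc(C=O)cc1Br
F8 | step 5 | 1,3-dibromo-5-ethynyl-2-methoxybenzene | COc1c(Br)cc(C#C)cc1Br
F9 | step 5 | 3-(3,5-dibromo-4-methoxyphenyl)prop-2-ynoic acid | COc1c(Br)cc(C#CC(=O)O)cc1Br
F10 | step 5 | (Z)-3-(3,5-dibromo-4-methoxyphenyl)-3-iodoprop-2-enoic acid | COc1c(Br)cc(/C(I)=C/C(=O)O)cc1Br
F11 | step 5 | (Z)-5-(3,5-dibromo-4-methoxybenzylidene)-4-(3,5-dibromo-4-methoxyphenyl)furan-2(5H)-one | O=C1C=C(c2cc(Br)c(OC)c(Br)c2)/C(=C/c2cc(Br)c(OC)c(Br)c2)O1
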